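Before anyone filters this flask for recovered solid substrate, settle where the charge has gone.

| setting | Sunday's | Tuesday's | flask |
|---|---|---|---|
| solid substrate | 0.50 mM | 0.50 mM | 0.50 mM |
| solid reagent | 0.35 mM | 0.70 mM | 0.350 mM |
| remark | the very flask that is asked about, followed so far | run made earlier |  |
| time |  |  | 5.0 min |

Sunday's run (percent of the solid substrate charged)

| time / s | target / % | solid product / % |
|---|---|---|
| 10.0 | 5.6 | 1.4 |
| 20.0 | 17.0 | 0 |
| 40.0 | 25.1 | 0.5 |
| 60.0 | 26.3 | 0.8 |

Tuesday's run (percent of the solid substrate charged)

| time / min | target / % | solid product / % |
|---|---|---|
| 0.250 | 11.8 | 0.3 |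
| 0.667 | 26.6 | 0.2 |
| 1.50 | 30.1 | 0.1 |
| 4.00 | 32.1 | 0 |

(scatter of a reading: 1 percentage point)

- target is meant together with its solid product
- solid, in amounts per volume of the solution: solid substrate, solid product, solid reagent
- at the start none of the solid substrate is in solution
- at the start none of the solid reagent is in solution
- dissolved substrate means what is dissolved; the solid is not counted in it

* target and solid product together at 5.0 min, in percent of the solid substrate charged
* concentration of dissolved substrate in solution at 5.0 min, in percent of saturation

Sunday's last reading, at 60.0 s, leaves 72.9% of the charge as the missing share, the part that is neither target nor solid product. Tuesday's last reading leaves 67.9%. Two chemists read these numbers differently.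

The first says the missing share is still solid substrate and the reagent has died. Her forecast is 28% (26% to 31%) for y and 95% (70% to 100%) for sat. In her words: “Once the reagent is dead, nothing consumes dissolved substrate”.

The second looks at Tuesday's run. It held 1.40 equivalents of solid reagent, so solid substrate was its limiting reagent by charge. Yet Tuesday's last reading, at 4.00 min, stands 5 percentage points above Sunday's last, at 60.0 s, with twice the solid reagent and a longer run behind it. Since that reading rose less than the reagent did, he reads the missing share as already spent in solution on something unread. He expects a nearly empty solution, but gives no figure.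

The flask gives 29.8% for y and 1.47% for sat.

    solid substrate ⇌ dissolved substrate, rate k1*(cs1 - [dissolved substrate]) while solid is left; crystals form when [dissolved substrate] > cs1 (solubility = 0.270 mM, k = 0.400 s⁻¹)
    dissolved substrate + partner → target (k = 290 M⁻¹ s⁻¹)
    2 dissolved substrate → side product (k = 53.0 M⁻¹ s⁻¹)
    solid product ⇌ target, rate k4*(cs4 - [target]) while solid is left; crystals form when [target] > cs4 (solubility = 0.160 mM, k = 3.70 s⁻¹)
    solid reagent ⇌ partner, rate k5*(cs5 - [partner]) while solid is left; crystals form when [partner] > cs5 (solubility = 0.260 mM, k = 0.0990 s⁻¹)
    target ⇌ isomer of the product (K = 1.20, k = 0.190 s⁻¹)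

The forecast's y lies within its range, but its sat does not, and solid substrate stands at 0% by 0.500 min. The missing share, 72.9% at 60.0 s, is 70.2% at 5.0 min, held as side product 33.7%, isomer of the product 35.7% and dissolved substrate 0.792%. The first view's dead reagent fits the neighbour with 0.85 mM of solid substrate, where partner is down to 1.54 × 10⁻⁴ mM. Its missing share is 81.3%, with solid substrate at 0% and side product at 55.2%.

The data are calculated on assumed constants, noise included.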